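**Retrosynthetic overview** (chain locants C1'–C8', C1' being the OCH2 carbon)
- The C6' hydroperoxide is introduced last, by SN2 inversion of a 6'R mesylate with a masked hydroperoxide, followed by one acidic unmasking of the OOH and the C4' hydroxyl.
- The only ring formed is the pyranone, closed at O1–C8a: C8a is the single free ortho carbon of the tolyl ring (the other ortho carbon is C5 and carries the methyl), and C4 already holds the chain oxygen as an enol ether. An (E)-3-alkoxy-3-(2-methylphenyl)acrylic acid is therefore closed by anodic C–H lactonization.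
- That acid comes from Mitsunobu O-alkylation of ethyl 3-(2-methylphenyl)-3-oxopropanoate with the chain alcohol, then saponification.
- The chain alcohol comes from a boron aldol of 3-methylbut-3-en-2-one with (E)-4-acetoxy-2-methylbut-2-enal (C4'–C5' bond, sets 4'S), then silylation, catalyst-controlled ketone reduction (6'R), second silylation and deacetylation.

Key step: step 9

Remark on the chemistry: in step 2 the sense of induction is taken from the usual behaviour of diisopinocampheylboron enolates of methyl ketones, for which the reagent from (−)-α-pinene sends the enolate to the Si face of the aldehyde.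

**Step 1**
Reactants: 1 3-methylbut-2-en-1-yl acetate (prenyl acetate)
Product: 2 (2E)-3-methyl-4-oxobut-2-en-1-yl acetate
Conditions: SeO2 (1.1 equiv), 1,4-dioxane, 90 °C
Reagents that add atoms: selenium dioxide, O=[Se]=O
Why: Riley allylic oxidation (ene reaction, then [2,3]-sigmatropic shift) attacks the E-methyl group of the trisubstituted alkene and runs on to the enal with the E geometry kept, the acetate being inert.

**Step 2**
Reactants: 3 3-methylbut-3-en-2-one; 2 (2E)-3-methyl-4-oxobut-2-en-1-yl acetate
Product: 6 (2E,4S)-4-hydroxy-3,7-dimethyl-6-oxoocta-2,7-dien-1-yl acetate, via boron enolate 4 (not isolated), via boron aldolate 5 (not isolated)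
Conditions: (+)-Ipc2BCl [(+)-B-chlorodiisopinocampheylborane, from (−)-α-pinene], Et3N, Et2O, 0 °C; then 2, −78 → −20 °C; then H2O2, MeOH, pH 7 buffer, 0 °C
Reagents that add atoms: none
Why: Reagent-controlled boron aldol reaction of a methyl ketone: enolization can occur only at the CH3 group, and the isopinocampheyl ligands should direct the boron enolate to the Si face of the enal through a cyclic transition state, setting C4 as S.

**Step 3**
Reactants: 6 (2E,4S)-4-hydroxy-3,7-dimethyl-6-oxoocta-2,7-dien-1-yl acetate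
Product: 7 (2E,4S)-4-[(tert-butyldimethylsilyl)oxy]-3,7-dimethyl-6-oxoocta-2,7-dien-1-yl acetate
Conditions: t-BuMe2SiOTf, 2,6-lutidine, CH2Cl2, −78 °C
Reagents that add atoms: tert-butyldimethylsilyl trifluoromethanesulfonate, CC(C)(C)[Si](C)(C)OS(=O)(=O)C(F)(F)F
Why: Silylation of the secondary alcohol with a silyl triflate and a hindered base at −78 °C should be faster than retro-aldol cleavage or β-elimination of the β-hydroxy enone, and C4 is not touched.

**Step 4**
Reactants: 7 (2E,4S)-4-[(tert-butyldimethylsilyl)oxy]-3,7-dimethyl-6-oxoocta-2,7-dien-1-yl acetate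
Product: 9 (2E,4S,6R)-4-[(tert-butyldimethylsilyl)oxy]-6-hydroxy-3,7-dimethylocta-2,7-dien-1-yl acetate, via catecholborate ester 8 (not isolated)
Conditions: (S)-Me-CBS [(3aS)-1-methyl-3,3-diphenyltetrahydro-1H,3H-pyrrolo[1,2-c][1,3,2]oxazaborole] (20 mol%), catecholborane, toluene, −78 °C; then MeOH, pH 7 buffer
Reagents that add atoms: none
Why: Corey–Bakshi–Shibata reduction under catalyst control: the isopropenyl group acts as the large substituent, so the (S)-oxazaborolidine should deliver hydride to give the 6R allylic alcohol by 1,2-reduction; catecholborane at −78 °C leaves the alkenes and the acetate alone, and the 4R,6R product arising from the minor aldol enantiomer is a diastereomer that is removed here by chromatography.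

**Step 5**
Reactants: 9 (2E,4S,6R)-4-[(tert-butyldimethylsilyl)oxy]-6-hydroxy-3,7-dimethylocta-2,7-dien-1-yl acetate
Product: 10 (2E,4S,6R)-4-[(tert-butyldimethylsilyl)oxy]-3,7-dimethyl-6-[(triethylsilyl)oxy]octa-2,7-dien-1-yl acetate
Conditions: Et3SiCl, imidazole, CH2Cl2, 0 °C
Reagents that add atoms: chlorotriethylsilane, CC[Si](Cl)(CC)CC
Why: Standard silylation of a secondary allylic alcohol; the triethylsilyl ether is chosen because it can later be cleaved beside the tert-butyldimethylsilyl ether.

**Step 6**
Reactants: 10 (2E,4S,6R)-4-[(tert-butyldimethylsilyl)oxy]-3,7-dimethyl-6-[(triethylsilyl)oxy]octa-2,7-dien-1-yl acetate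
Product: 11 (2E,4S,6R)-4-[(tert-butyldimethylsilyl)oxy]-3,7-dimethyl-6-[(triethylsilyl)oxy]octa-2,7-dien-1-ol
Conditions: K2CO3 (0.2 equiv), MeOH, 0 °C
Reagents that add atoms: none
Why: Carbonate-catalysed transesterification removes the primary allylic acetate, while both secondary silyl ethers should be stable to these mild basic conditions at 0 °C.

**Step 7**
Reactants: 11 (2E,4S,6R)-4-[(tert-butyldimethylsilyl)oxy]-3,7-dimethyl-6-[(triethylsilyl)oxy]octa-2,7-dien-1-ol; 12 ethyl 3-(2-methylphenyl)-3-oxopropanoate
Product: 13 ethyl (2E)-3-{[(2E,4S,6R)-4-[(tert-butyldimethylsilyl)oxy]-3,7-dimethyl-6-[(triethylsilyl)oxy]octa-2,7-dien-1-yl]oxy}-3-(2-methylphenyl)prop-2-enoate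
Conditions: PPh3, diisopropyl azodicarboxylate, toluene, 0 → 20 °C
Reagents that add atoms: none
Why: Mitsunobu reaction: the β-keto ester (pKa about 11) is deprotonated by the betaine and its ketone oxygen attacks the primary alkoxyphosphonium ion at C1' by SN2, the hard electrophile favouring O- over C-alkylation and the E enol ether (alkoxy trans to the ester, aryl cis to it) being the more stable geometry; no stereocentre is touched.

**Step 8**
Reactants: 13 ethyl (2E)-3-{[(2E,4S,6R)-4-[(tert-butyldimethylsilyl)oxy]-3,7-dimethyl-6-[(triethylsilyl)oxy]octa-2,7-dien-1-yl]oxy}-3-(2-methylphenyl)prop-2-enoate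
Product: 15 (2E)-3-{[(2E,4S,6R)-4-[(tert-butyldimethylsilyl)oxy]-3,7-dimethyl-6-[(triethylsilyl)oxy]octa-2,7-dien-1-yl]oxy}-3-(2-methylphenyl)prop-2-enoic acid, via lithium carboxylate 14 (not isolated)
Conditions: LiOH·H2O, THF/MeOH/H2O, 0 → 20 °C; then 0.5 M HCl to pH 4–5, 0 °C, extraction into EtOAc
Reagents that add atoms: lithium hydroxide, [Li+].[OH-]
Why: Saponification by acyl–oxygen cleavage of the β-alkoxyacrylate; cold acidification only to pH 4–5 spares the enol ether and the triethylsilyl ether, and the acid is used at once without heating because the allyl vinyl ether could undergo Claisen rearrangement.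

**Step 9**
Reactants: 15 (2E)-3-{[(2E,4S,6R)-4-[(tert-butyldimethylsilyl)oxy]-3,7-dimethyl-6-[(triethylsilyl)oxy]octa-2,7-dien-1-yl]oxy}-3-(2-methylphenyl)prop-2-enoic acid
Product: 16 4-{[(2E,4S,6R)-4-[(tert-butyldimethylsilyl)oxy]-3,7-dimethyl-6-[(triethylsilyl)oxy]octa-2,7-dien-1-yl]oxy}-5-methyl-2H-chromen-2-one
Conditions: undivided cell, graphite anode, Pt cathode, constant current (about 2.2 F/mol), n-Bu4NBF4 (0.1 M), 2,6-lutidine (1 equiv), MeCN, 0–5 °C
Reagents that add atoms: none
Why: The lutidinium carboxylate of 15 is oxidised at the anode by one electron to an alkenoyloxy radical, which loses CO2 only slowly; its oxygen adds to the free ortho carbon of the tolyl ring (the future C8a), the cyclohexadienyl radical is oxidised again and loses a proton to restore the arene, and protons are reduced to H2 at the cathode. The closest known reaction type is the anodic dehydrogenative lactonization of biaryl-2-carboxylic acids to benzocoumarins, together with the oxidative cyclization of 3-arylacrylic acids to coumarins. The pyranone ring closes by O–C(aryl) bond formation through a six-membered transition state, a 6-endo closure with respect to the ipso–ortho bond of the arene (5-exo ipso attack followed by 1,2-shift of the acyloxy group would lead to the same ring). No stereocentre is formed, and C4' and C6' are remote from the radical. The step needs regioselectivity on the arene, chemoselectivity against the chain and the right alkene geometry: the methyl group blocks the second ortho carbon so that only closure at C8a can rearomatise (5-methyl isomer), the carboxylate should be oxidised at lower potential than the isolated alkenes, the silyl ethers and the acceptor-substituted enol ether, and the E geometry from step 7 holds the aryl ring cis to the carboxyl group.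

**Step 10**
Reactants: 16 4-{[(2E,4S,6R)-4-[(tert-butyldimethylsilyl)oxy]-3,7-dimethyl-6-[(triethylsilyl)oxy]octa-2,7-dien-1-yl]oxy}-5-methyl-2H-chromen-2-one
Product: 17 4-{[(2E,4S,6R)-4-[(tert-butyldimethylsilyl)oxy]-6-hydroxy-3,7-dimethylocta-2,7-dien-1-yl]oxy}-5-methyl-2H-chromen-2-one
Conditions: pyridinium p-toluenesulfonate (10 mol%), MeOH/CH2Cl2 (1:1), 0 °C
Reagents that add atoms: none
Why: Acid-catalysed methanolysis distinguishes the two silyl ethers by size, the triethylsilyl ether being cleaved much faster than the hindered tert-butyldimethylsilyl ether, and the 4-alkoxycoumarin should tolerate this weak acid.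

**Step 11**
Reactants: 17 4-{[(2E,4S,6R)-4-[(tert-butyldimethylsilyl)oxy]-6-hydroxy-3,7-dimethylocta-2,7-dien-1-yl]oxy}-5-methyl-2H-chromen-2-one
Product: 18 (3R,5S,6E)-5-[(tert-butyldimethylsilyl)oxy]-2,6-dimethyl-8-[(5-methyl-2-oxo-2H-chromen-4-yl)oxy]octa-1,6-dien-3-yl methanesulfonate (the 6'R mesylate)
Conditions: (MeSO2)2O, Et3N, CH2Cl2, −30 °C; cold work-up, used at once
Reagents that add atoms: methanesulfonic anhydride, CS(=O)(=O)OS(C)(=O)=O
Why: Sulfonylation of the secondary allylic alcohol occurs at oxygen with retention at C6', and the anhydride is used so that no chloride is present to displace the allylic mesylate.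

**Step 12**
Reactants: 19 2,3-dimethylbut-2-ene
Product: 20 2-methoxypropan-2-yl hydroperoxide
Conditions: O3, MeOH/CH2Cl2, −78 °C; then N2 purge, kept as a cold solution
Reagents that add atoms: ozone, [O-][O+]=O; methanol, CO
Why: Ozonolysis in methanol: the Criegee carbonyl oxide released from the primary ozonide is trapped by methanol to give the α-methoxy hydroperoxide, a hydroperoxide protected as a peroxyketal.

**Step 13**
Reactants: 18 the 6'R mesylate; 20 2-methoxypropan-2-yl hydroperoxide
Product: 21 4-{[(2E,4S,6S)-4-[(tert-butyldimethylsilyl)oxy]-6-[(2-methoxypropan-2-yl)peroxy]-3,7-dimethylocta-2,7-dien-1-yl]oxy}-5-methyl-2H-chromen-2-one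
Conditions: CsOH·H2O, 20 (3 equiv), DMF, 0 °C; then 18, 0 °C
Reagents that add atoms: none
Why: SN2 displacement of a secondary sulfonate by a peroxy anion (an α-effect nucleophile) in a dipolar aprotic solvent should go with inversion, turning 6'R into 6'S; the monoprotected hydroperoxide cannot be alkylated twice, and the low temperature disfavours SN2' attack and elimination.

**Step 14**
Reactants: 21 4-{[(2E,4S,6S)-4-[(tert-butyldimethylsilyl)oxy]-6-[(2-methoxypropan-2-yl)peroxy]-3,7-dimethylocta-2,7-dien-1-yl]oxy}-5-methyl-2H-chromen-2-one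
Product: 23 4-{[(2E,4S,6S)-6-hydroperoxy-4-hydroxy-3,7-dimethylocta-2,7-dien-1-yl]oxy}-5-methyl-2H-chromen-2-one (CNP0307284.1), via hydroperoxide silyl ether 22 (not isolated)
Conditions: 48% aq. HF/MeCN (1:19), 0 → 20 °C, polypropylene vessel
Reagents that add atoms: none
Why: Aqueous HF should first hydrolyse the acid-labile peroxyketal (to acetone, methanol and the hydroperoxide) and then cleave the silyl ether as the fluorosilane; neither C4' nor C6' is ionised under these conditions, so both configurations are kept.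

**Compound list**
1 | 3-methylbut-2-en-1-yl acetate | CC(C)=CCOC(C)=O | starting material
2 | (2E)-3-methyl-4-oxobut-2-en-1-yl acetate | O=C/C(C)=C/COC(C)=O | intermediate
3 | 3-methylbut-3-en-2-one | C=C(C)C(C)=O | starting material
4 | 2-[bis(isopinocampheyl)boryloxy]-3-methylbuta-1,3-diene, Ipc groups from (−)-α-pinene | C=C(C)C(=C)OB([C@H]1C[C@H]2C[C@@H]([C@@H]1C)C2(C)C)[C@H]1C[C@H]2C[C@@H]([C@@H]1C)C2(C)C | intermediate
5 | diisopinocampheylboron aldolate of 6 | C=C(C)C(=O)C[C@H](OB([C@H]1C[C@H]2C[C@@H]([C@@H]1C)C2(C)C)[C@H]1C[C@H]2C[C@@H]([C@@H]1C)C2(C)C)/C(C)=C/COC(C)=O | intermediate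
6 | (2E,4S)-4-hydroxy-3,7-dimethyl-6-oxoocta-2,7-dien-1-yl acetate | C=C(C)C(=O)C[C@H](O)/C(C)=C/COC(C)=O | intermediate
7 | (2E,4S)-4-[(tert-butyldimethylsilyl)oxy]-3,7-dimethyl-6-oxoocta-2,7-dien-1-yl acetate | C=C(C)C(=O)C[C@H](O[Si](C)(C)C(C)(C)C)/C(C)=C/COC(C)=O | intermediate
8 | 2-alkoxy-1,3,2-benzodioxaborole (catecholborate ester) of 9 | C=C(C)[C@@H](C[C@H](O[Si](C)(C)C(C)(C)C)/C(C)=C/COC(C)=O)OB1Oc2ccccc2O1 | intermediate
9 | (2E,4S,6R)-4-[(tert-butyldimethylsilyl)oxy]-6-hydroxy-3,7-dimethylocta-2,7-dien-1-yl acetate | C=C(C)[C@@H](C[C@H](O[Si](C)(C)C(C)(C)C)/C(C)=C/COC(C)=O)O | intermediate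
10 | (2E,4S,6R)-4-[(tert-butyldimethylsilyl)oxy]-3,7-dimethyl-6-[(triethylsilyl)oxy]octa-2,7-dien-1-yl acetate | C=C(C)[C@@H](C[C@H](O[Si](C)(C)C(C)(C)C)/C(C)=C/COC(C)=O)O[Si](CC)(CC)CC | intermediate
11 | (2E,4S,6R)-4-[(tert-butyldimethylsilyl)oxy]-3,7-dimethyl-6-[(triethylsilyl)oxy]octa-2,7-dien-1-ol | C=C(C)[C@@H](C[C@H](O[Si](C)(C)C(C)(C)C)/C(C)=C/CO)O[Si](CC)(CC)CC | intermediate
12 | ethyl 3-(2-methylphenyl)-3-oxopropanoate | CCOC(=O)CC(=O)c1ccccc1C | starting material
13 | ethyl (2E)-3-{[(2E,4S,6R)-4-[(tert-butyldimethylsilyl)oxy]-3,7-dimethyl-6-[(triethylsilyl)oxy]octa-2,7-dien-1-yl]oxy}-3-(2-methylphenyl)prop-2-enoate | C=C(C)[C@@H](C[C@H](O[Si](C)(C)C(C)(C)C)/C(C)=C/CO/C(=C/C(=O)OCC)c1ccccc1C)O[Si](CC)(CC)CC | intermediate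
14 | lithium salt of acid 15 | [Li+].C=C(C)[C@@H](C[C@H](O[Si](C)(C)C(C)(C)C)/C(C)=C/CO/C(=C/C(=O)[O-])c1ccccc1C)O[Si](CC)(CC)CC | intermediate
15 | (2E)-3-{[(2E,4S,6R)-4-[(tert-butyldimethylsilyl)oxy]-3,7-dimethyl-6-[(triethylsilyl)oxy]octa-2,7-dien-1-yl]oxy}-3-(2-methylphenyl)prop-2-enoic acid | C=C(C)[C@@H](C[C@H](O[Si](C)(C)C(C)(C)C)/C(C)=C/CO/C(=C/C(=O)O)c1ccccc1C)O[Si](CC)(CC)CC | intermediate
16 | 4-{[(2E,4S,6R)-4-[(tert-butyldimethylsilyl)oxy]-3,7-dimethyl-6-[(triethylsilyl)oxy]octa-2,7-dien-1-yl]oxy}-5-methyl-2H-chromen-2-one | C=C(C)[C@@H](C[C@H](O[Si](C)(C)C(C)(C)C)/C(C)=C/COc1cc(=O)oc2cccc(C)c12)O[Si](CC)(CC)CC | intermediate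
17 | 4-{[(2E,4S,6R)-4-[(tert-butyldimethylsilyl)oxy]-6-hydroxy-3,7-dimethylocta-2,7-dien-1-yl]oxy}-5-methyl-2H-chromen-2-one | C=C(C)[C@@H](C[C@H](O[Si](C)(C)C(C)(C)C)/C(C)=C/COc1cc(=O)oc2cccc(C)c12)O | intermediate
18 | (3R,5S,6E)-5-[(tert-butyldimethylsilyl)oxy]-2,6-dimethyl-8-[(5-methyl-2-oxo-2H-chromen-4-yl)oxy]octa-1,6-dien-3-yl methanesulfonate | C=C(C)[C@@H](C[C@H](O[Si](C)(C)C(C)(C)C)/C(C)=C/COc1cc(=O)oc2cccc(C)c12)OS(C)(=O)=O | intermediate
19 | 2,3-dimethylbut-2-ene | CC(C)=C(C)C | starting material
20 | 2-methoxypropan-2-yl hydroperoxide | COC(C)(C)OO | intermediate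
21 | 4-{[(2E,4S,6S)-4-[(tert-butyldimethylsilyl)oxy]-6-[(2-methoxypropan-2-yl)peroxy]-3,7-dimethylocta-2,7-dien-1-yl]oxy}-5-methyl-2H-chromen-2-one | C=C(C)[C@H](C[C@H](O[Si](C)(C)C(C)(C)C)/C(C)=C/COc1cc(=O)oc2cccc(C)c12)OOC(C)(C)OC | intermediate
22 | 4-{[(2E,4S,6S)-4-[(tert-butyldimethylsilyl)oxy]-6-hydroperoxy-3,7-dimethylocta-2,7-dien-1-yl]oxy}-5-methyl-2H-chromen-2-one | C=C(C)[C@H](C[C@H](O[Si](C)(C)C(C)(C)C)/C(C)=C/COc1cc(=O)oc2cccc(C)c12)OO | intermediate
23 | 4-{[(2E,4S,6S)-6-hydroperoxy-4-hydroxy-3,7-dimethylocta-2,7-dien-1-yl]oxy}-5-methyl-2H-chromen-2-one (CNP0307284.1) | C=C(C)[C@H](C[C@H](O)/C(C)=C/COc1cc(=O)oc2cccc(C)c12)OO | target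

**Step count**
Total: 14 steps. Longest linear sequence: 13 steps (steps 1–11, 13 and 14, from 1); step 12 prepares the peroxide reagent.

**Steps most likely to fail**

1. Step 9 (anodic lactonization). Electron transfer may start at the aryl enol ether π-system instead of the carboxylate, or the carboxyl radical may abstract a benzylic hydrogen from the ortho methyl group or decarboxylate before it closes onto C8a. Fallback: the coumarin is brought in ready-made. The fallback sets out from alcohol 11. 4-Hydroxy-5-methyl-2H-chromen-2-one F1 is made from commercial 1-(2-hydroxy-6-methylphenyl)ethanone with diethyl carbonate and NaH in toluene at 100 °C. F1 is then joined to 11 by Mitsunobu etherification (PPh3, diisopropyl azodicarboxylate, THF, 0 °C), and the 4-O-alkyl product is separated from any 2-O-alkyl chromone. This gives 16, where the route is rejoined before step 10.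

2. Step 13 (peroxide displacement). The peroxy anion may attack the allylic terminus C8' (SN2'), act as a base (E2 to the diene) or add to the coumarin lactone, and the allylic mesylate may ionise with loss of configuration. Fallback: the C6'–O bond is made by an ene reaction instead of a substitution. The fallback sets out from alcohol 17. Reductive 1,3-transposition through the allylic diazene (2-nitrobenzenesulfonylhydrazide, PPh3, diethyl azodicarboxylate, THF, −30 → 20 °C; loss of sulfinic acid, then of N2) removes the C6' oxygen and moves the alkene to C6'=C7'. This gives 4-{[(2E,4S)-4-[(tert-butyldimethylsilyl)oxy]-3,7-dimethylocta-2,6-dien-1-yl]oxy}-5-methyl-2H-chromen-2-one F2. Schenck ene reaction of F2 with singlet oxygen (O2, 5,10,15,20-tetraphenylporphyrin, visible light, CH2Cl2, 0 °C) places the hydroperoxide at C6' and the alkene at C7'=C8'. This reaction is not selective at C6' and also forms the tertiary C7' hydroperoxide, so the 6'S isomer must be separated by HPLC. It is compound 22, where the route is rejoined; 22 is desilylated under the conditions of step 14.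

3. Step 7 (Mitsunobu O-alkylation). The ambident enolate may be alkylated at carbon, the alkoxyphosphonium ion may be attacked with allylic transposition, or the enol ether may form with the aryl group trans to the ester. Fallback: the O–C3 bond is made by conjugate addition, which cannot give C-alkylation. The fallback sets out from alcohol 11. Ethyl 3-(2-methylphenyl)prop-2-ynoate F3 is made from 1-ethynyl-2-methylbenzene with n-BuLi and ethyl chloroformate in THF at −78 °C. The alkoxide of 11 is added to F3 in a base-catalysed oxa-Michael addition (NaH 10 mol%, THF, 0 °C), which can equilibrate by reversible addition to the more stable E isomer. The route is rejoined at ester 13.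

**Further compounds**
F1 | step 9 | 4-hydroxy-5-methyl-2H-chromen-2-one | Cc1cccc2oc(=O)cc(O)c12
F2 | step 13 | 4-{[(2E,4S)-4-[(tert-butyldimethylsilyl)oxy]-3,7-dimethylocta-2,6-dien-1-yl]oxy}-5-methyl-2H-chromen-2-one | CC(C)=CC[C@H](O[Si](C)(C)C(C)(C)C)/C(C)=C/COc1cc(=O)oc2cccc(C)c12
F3 | step 7 | ethyl 3-(2-methylphenyl)prop-2-ynoate | CCOC(=O)C#Cc1ccccc1C
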